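**Retrosynthetic overview**
1. Last bond: the depsidone ester between the ring A carboxyl carbon and the ring B C6 oxygen (seven-membered dioxepinone), closed by base-free dehydration of keto acid 24, which comes from isocoumarin 25 by hydroxide opening.
2. Key disconnection: the aryl–CH2 bond of the 2-oxoheptyl chain. On ring A the chain carbon (C6) is ortho to the carboxyl-bearing carbon (C1), and the other ortho carbon (C2) holds the diaryl ether oxygen. The free CO2H of diaryl ether acid 19 therefore has one open ortho C–H, and trivalent-rhodium C–H acylmethylation with ylide 23 plus cyclodehydration gives 25.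
3. Diaryl ether: SNAr of the ring B hydroquinone 10 (methyl orsellinate, 4-O-benzylation, Elbs oxidation) on 2-fluoro-4-methoxybenzaldehyde, later CHO to CO2H.
4. Spiro acylketal lactone: lateral lithiation of the ring B toluate, acylation with (R)-6-methyloxan-2-one (from (R)-propylene oxide), acid spirocyclisation under thermodynamic control.
5. Ring order: rings A and B are bought; oxane and isochromanone lactone (step 8); isocoumarin pyranone as a temporary ring (step 12); dioxepinone (step 14).

Key step: step 12

Remark (numbering): ring A is C1 (carboxyl carbon), C2 (ether oxygen), C4 (OMe), C6 (chain). Ring B is numbered as the isochroman-1-one: C1 lactone carbonyl, C3 spiro carbon, C4 CH2, C5 ether oxygen, C6 depsidone oxygen, C8 chelated OH.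
Remark (assumption): the (S) spiro carbon is taken to be the thermodynamic epimer, with the lactone oxygen axial on the oxane chair and the (R)-methyl equatorial, so acid equilibration is relied on to set it.
Remark (end game): a depsidone with a 2-oxoalkyl chain ortho to its carbonyl is expected to revert under base to the isocoumarin and the ring B phenoxide, because the phenoxide is far more stable than the ketone enolate. The isocoumarin is therefore opened with hydroxide and the depsidone closed by a base-free dehydration, not by phenoxide transacylation.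

**Step 1**
Reactants: 1 (R)-propylene oxide; 2 ethyl propiolate
Product: 4 ethyl (R)-5-hydroxyhex-2-ynoate, via ethyl 3-lithiopropiolate 3 (not isolated)
Conditions: 2, n-BuLi, THF, −78 °C; BF3·OEt2; then 1, −78 °C; aq NH4Cl
Reagents that add atoms: none
Why: Lewis-acid-assisted alkynylation of an epoxide (Yamaguchi–Hirao reaction), in which the lithium acetylide opens the BF3-activated epoxide by SN2 at its unsubstituted carbon, so the (R) carbinol carbon of 1 is carried over untouched.

**Step 2**
Reactants: 4 ethyl (R)-5-hydroxyhex-2-ynoate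
Product: 6 (R)-6-methyloxan-2-one, via ethyl (R)-5-hydroxyhexanoate 5 (not isolated)
Conditions: H2 (1 atm), Pd/C, EtOAc, rt; then TsOH·H2O (cat.), CH2Cl2, rt
Reagents that add atoms: none
Why: Heterogeneous hydrogenation of the alkyne to the saturated δ-hydroxy ester followed by acid-catalysed lactonisation with loss of ethanol, neither of which touches the stereocentre.

**Step 3**
Reactants: 7 methyl orsellinate
Product: 8 methyl 4-(benzyloxy)-2-hydroxy-6-methylbenzoate
Conditions: BnBr (1.05 equiv), K2CO3, acetone, reflux
Reagents that add atoms: benzyl bromide, BrCc1ccccc1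
Why: Williamson etherification that should be selective for the 4-hydroxyl, because the 2-hydroxyl is hydrogen-bonded to the ester carbonyl and is a much poorer nucleophile.

**Step 4**
Reactants: 8 methyl 4-(benzyloxy)-2-hydroxy-6-methylbenzoate
Product: 10 methyl 4-(benzyloxy)-3,6-dihydroxy-2-methylbenzoate, via potassium aryl sulfate 9 (not isolated)
Conditions: K2S2O8, aq KOH, pyridine, 0 °C to rt; then aq HCl, 80 °C
Reagents that add atoms: potassium peroxodisulfate, [K+].[K+].[O-]S(=O)(=O)OOS(=O)(=O)[O-]
Why: Elbs persulfate oxidation, in which the only phenoxide attacks the peroxide oxygen through the free carbon para to it (the future C5 of ring B, meta to the ester), and hot aqueous acid then hydrolyses the aryl sulfate to the hydroquinone.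

**Step 5**
Reactants: 10 methyl 4-(benzyloxy)-3,6-dihydroxy-2-methylbenzoate; 11 2-fluoro-4-methoxybenzaldehyde
Product: 12 methyl 4-(benzyloxy)-3-(2-formyl-5-methoxyphenoxy)-6-hydroxy-2-methylbenzoate
Conditions: K2CO3, DMF, 100 °C, argon
Reagents that add atoms: none
Why: Nucleophilic aromatic substitution (addition–elimination through a Meisenheimer adduct) of fluoride ortho to the formyl group by the non-chelated 3-phenoxide, the ester-chelated 6-hydroxyl being too weak a nucleophile to compete.

**Step 6**
Reactants: 12 methyl 4-(benzyloxy)-3-(2-formyl-5-methoxyphenoxy)-6-hydroxy-2-methylbenzoate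
Product: 13 methyl 4,6-bis(benzyloxy)-3-(2-formyl-5-methoxyphenoxy)-2-methylbenzoate
Conditions: BnBr, K2CO3, DMF, 60 °C
Reagents that add atoms: benzyl bromide, BrCc1ccccc1
Why: Williamson benzylation of the chelated phenol under more forcing conditions, which removes the acidic proton before the lithiation and does not affect the non-enolisable aldehyde.

**Step 7**
Reactants: 13 methyl 4,6-bis(benzyloxy)-3-(2-formyl-5-methoxyphenoxy)-2-methylbenzoate
Product: 14 methyl 4,6-bis(benzyloxy)-3-[2-(1,3-dioxolan-2-yl)-5-methoxyphenoxy]-2-methylbenzoate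
Conditions: HOCH2CH2OH, pyridinium p-toluenesulfonate (cat.), benzene, reflux (Dean–Stark)
Reagents that add atoms: ethylene glycol, OCCO
Why: Acid-catalysed acetalisation with azeotropic removal of water, which protects the aldehyde from the benzylic anion of the next step, while the hindered 2,6-disubstituted methyl ester does not transesterify.

**Step 8**
Reactants: 14 methyl 4,6-bis(benzyloxy)-3-[2-(1,3-dioxolan-2-yl)-5-methoxyphenoxy]-2-methylbenzoate; 6 (R)-6-methyloxan-2-one
Product: 17 2-{[(3S,6'R)-6,8-bis(benzyloxy)-6'-methyl-1-oxospiro[isochromane-3,2'-oxan]-5-yl]oxy}-4-methoxybenzaldehyde, via benzylic lithium compound 15 (not isolated), via open hydroxy keto ester 16 (not isolated)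
Conditions: LiN(iPr)2 (1.2 equiv), THF, −78 °C; 6 (1.5 equiv), −78 to 0 °C; then 2 M HCl, THF, 40 °C
Reagents that add atoms: water, O
Why: Lateral lithiation of an ortho-toluate and acylation of the benzylic anion by the lactone give the δ-hydroxy benzyl ketone (partly as its lactolate), and aqueous acid then hydrolyses the dioxolane and closes the spiro acylketal lactone through the oxocarbenium ion with loss of methanol, the reversible ketalisation settling on the (S) spiro carbon because that epimer has the lactone oxygen axial (anomeric effect) and the (R)-methyl equatorial on the oxane chair.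

**Step 9**
Reactants: 17 2-{[(3S,6'R)-6,8-bis(benzyloxy)-6'-methyl-1-oxospiro[isochromane-3,2'-oxan]-5-yl]oxy}-4-methoxybenzaldehyde
Product: 18 2-{[(3S,6'R)-6,8-bis(benzyloxy)-6'-methyl-1-oxospiro[isochromane-3,2'-oxan]-5-yl]oxy}-4-methoxybenzoic acid
Conditions: NaClO2, NaH2PO4, 2-methyl-2-butene, t-BuOH/THF/H2O, 0 °C to rt
Reagents that add atoms: sodium chlorite, [Na+].[O-]Cl=O
Why: Pinnick oxidation of the aryl aldehyde at about pH 4, where the acylketal is stable and the alkene scavenger removes hypochlorous acid before it can chlorinate the electron-rich rings.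

**Step 10**
Reactants: 18 2-{[(3S,6'R)-6,8-bis(benzyloxy)-6'-methyl-1-oxospiro[isochromane-3,2'-oxan]-5-yl]oxy}-4-methoxybenzoic acid
Product: 19 2-{[(3S,6'R)-6,8-dihydroxy-6'-methyl-1-oxospiro[isochromane-3,2'-oxan]-5-yl]oxy}-4-methoxybenzoic acid
Conditions: H2 (1 atm), Pd/C, EtOAc/THF, rt
Reagents that add atoms: none
Why: Neutral hydrogenolysis of the two aryl benzyl ethers, which leaves the diaryl ether, the acid and the non-benzylic C–O bonds of the spiro acylketal untouched.

**Step 11**
Reactants: 20 hexanoyl chloride; 21 trimethylsulfoxonium iodide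
Product: 23 1-(dimethyloxo-λ6-sulfanylidene)heptan-2-one, via dimethylsulfoxonium methylide 22 (not isolated)
Conditions: 21 (3 equiv), KOtBu (3 equiv), THF, reflux; then 20, 0 °C to rt
Reagents that add atoms: none
Why: C-acylation of dimethylsulfoxonium methylide (the Corey–Chaykovsky reagent) by the acid chloride, a second equivalent of the methylide removing the acidic proton of the acylsulfoxonium salt to give the stabilised keto ylide.

**Step 12**
Reactants: 19 2-{[(3S,6'R)-6,8-dihydroxy-6'-methyl-1-oxospiro[isochromane-3,2'-oxan]-5-yl]oxy}-4-methoxybenzoic acid; 23 1-(dimethyloxo-λ6-sulfanylidene)heptan-2-one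
Product: 25 (3S,6'R)-6,8-dihydroxy-5-[(6-methoxy-1-oxo-3-pentyl-1H-isochromen-8-yl)oxy]-6'-methylspiro[isochromane-3,2'-oxan]-1-one, via keto acid 24 (not isolated)
Conditions: [(C5Me5)RhCl2]2 (5 mol%), AgSbF6 (20 mol%), NaOAc (0.5 equiv), 23 (1.5 equiv), ClCH2CH2Cl, 90 °C, argon
Reagents that add atoms: none
Why: AgSbF6 strips chloride from [(C5Me5)RhCl2]2, and the cationic trivalent rhodium carboxylate of 19 cleaves the ring A C6–H by concerted metalation–deprotonation to a five-membered rhodacycle; the ylide binds through carbon, loses dimethyl sulfoxide to give a rhodium carbene, the aryl group migrates to the carbene carbon (new aryl–CH2 bond) and protonolysis releases keto acid 24 and the catalyst. The closest known reaction type is the carboxylate-directed C–H acylmethylation and annulation of benzoic acids with sulfoxonium ylides to 3-substituted isocoumarins. The pyranone ring then closes by 6-exo-trig addition of the carboxyl oxygen to the ketone carbonyl, and the hot Lewis-acidic medium dehydrates the lactol to the enol lactone 25 (new C3–O bond). No stereocentre is formed, and the spiro acylketal, should it ionise, can only re-close to its thermodynamic epimer. The step needs site selectivity, which is secured because the other carbon ortho to the carboxylate carries the ether oxygen and both ring B carbons ortho to that oxygen are substituted, and it needs chemoselectivity for C–H coupling over O-alkylation of the acid or phenols by the ylide, which the acetate buffer and the fast chelation-assisted metalation are expected to favour.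

**Step 13**
Reactants: 25 (3S,6'R)-6,8-dihydroxy-5-[(6-methoxy-1-oxo-3-pentyl-1H-isochromen-8-yl)oxy]-6'-methylspiro[isochromane-3,2'-oxan]-1-one
Product: 24 2-{[(3S,6'R)-6,8-dihydroxy-6'-methyl-1-oxospiro[isochromane-3,2'-oxan]-5-yl]oxy}-4-methoxy-6-(2-oxoheptyl)benzoic acid
Conditions: LiOH (6 equiv), THF/H2O, 0 °C to rt, argon; then 1 M HCl to pH 3, 0 °C
Reagents that add atoms: lithium hydroxide, [Li+].[OH-]
Why: Alkaline hydrolysis of an enol lactone to the keto carboxylate, expected to be selective because under these conditions the ring B lactone carbonyl is conjugated to phenoxides at C6 (para) and C8 (ortho) and is thereby deactivated, while cold acidification returns the keto acid without the dehydrating conditions needed to re-form 25.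

**Step 14**
Reactants: 24 2-{[(3S,6'R)-6,8-dihydroxy-6'-methyl-1-oxospiro[isochromane-3,2'-oxan]-5-yl]oxy}-4-methoxy-6-(2-oxoheptyl)benzoic acid
Product: 26 target depsidone (ring A carboxyl esterified with the ring B C6 oxygen; 2-oxoheptyl and methoxy on ring A; chelated C8 hydroxyl and (3S,6'R) spiro acylketal lactone on ring B)
Conditions: dicyclohexylcarbodiimide (1.3 equiv), CH2Cl2 (1 mM), 0 °C to rt; chromatography on acid-washed silica
Reagents that add atoms: none
Why: Carbodiimide-mediated dehydrative lactonisation of a 2-(2-hydroxyaryloxy)benzoic acid, the classical depsidone closure, in which the C6 phenol is the only hydroxyl that can reach the O-acylisourea (seven-membered ring) and the absence of base should keep the ketone from enolising and re-forming the isocoumarin.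

**Compound list**
1 | (R)-propylene oxide | C[C@@H]1CO1 | starting material
2 | ethyl propiolate | CCOC(=O)C#C | starting material
3 | ethyl 3-lithiopropiolate | CCOC(=O)C#C[Li] | intermediate (not isolated)
4 | ethyl (R)-5-hydroxyhex-2-ynoate | CCOC(=O)C#CC[C@@H](C)O | intermediate
5 | ethyl (R)-5-hydroxyhexanoate | CCOC(=O)CCC[C@@H](C)O | intermediate (not isolated)
6 | (R)-6-methyloxan-2-one | C[C@@H]1CCCC(=O)O1 | intermediate
7 | methyl orsellinate | COC(=O)c1c(C)cc(O)cc1O | starting material
8 | methyl 4-(benzyloxy)-2-hydroxy-6-methylbenzoate | COC(=O)c1c(C)cc(OCc2ccccc2)cc1O | intermediate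
9 | potassium 6-(benzyloxy)-4-hydroxy-3-(methoxycarbonyl)-2-methylphenyl sulfate | COC(=O)c1c(C)c(OS(=O)(=O)[O-])c(OCc2ccccc2)cc1O.[K+] | intermediate (not isolated)
10 | methyl 4-(benzyloxy)-3,6-dihydroxy-2-methylbenzoate | COC(=O)c1c(C)c(O)c(OCc2ccccc2)cc1O | intermediate
11 | 2-fluoro-4-methoxybenzaldehyde | COc1ccc(C=O)c(F)c1 | starting material
12 | methyl 4-(benzyloxy)-3-(2-formyl-5-methoxyphenoxy)-6-hydroxy-2-methylbenzoate | COC(=O)c1c(C)c(Oc2cc(OC)ccc2C=O)c(OCc2ccccc2)cc1O | intermediate
13 | methyl 4,6-bis(benzyloxy)-3-(2-formyl-5-methoxyphenoxy)-2-methylbenzoate | COC(=O)c1c(C)c(Oc2cc(OC)ccc2C=O)c(OCc2ccccc2)cc1OCc1ccccc1 | intermediate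
14 | methyl 4,6-bis(benzyloxy)-3-[2-(1,3-dioxolan-2-yl)-5-methoxyphenoxy]-2-methylbenzoate | COC(=O)c1c(C)c(Oc2cc(OC)ccc2C2OCCO2)c(OCc2ccccc2)cc1OCc1ccccc1 | intermediate
15 | methyl 4,6-bis(benzyloxy)-3-[2-(1,3-dioxolan-2-yl)-5-methoxyphenoxy]-2-(lithiomethyl)benzoate | COC(=O)c1c(C[Li])c(Oc2cc(OC)ccc2C2OCCO2)c(OCc2ccccc2)cc1OCc1ccccc1 | intermediate (not isolated)
16 | methyl 4,6-bis(benzyloxy)-3-[2-(1,3-dioxolan-2-yl)-5-methoxyphenoxy]-2-[(6R)-6-hydroxy-2-oxoheptyl]benzoate | COC(=O)c1c(CC(=O)CCC[C@@H](C)O)c(Oc2cc(OC)ccc2C2OCCO2)c(OCc2ccccc2)cc1OCc1ccccc1 | intermediate (not isolated)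
17 | 2-{[(3S,6'R)-6,8-bis(benzyloxy)-6'-methyl-1-oxospiro[isochromane-3,2'-oxan]-5-yl]oxy}-4-methoxybenzaldehyde | O=Cc1ccc(OC)cc1Oc1c(OCc2ccccc2)cc(OCc2ccccc2)c2c1C[C@]1(CCC[C@@H](C)O1)OC2=O | intermediate
18 | 2-{[(3S,6'R)-6,8-bis(benzyloxy)-6'-methyl-1-oxospiro[isochromane-3,2'-oxan]-5-yl]oxy}-4-methoxybenzoic acid | OC(=O)c1ccc(OC)cc1Oc1c(OCc2ccccc2)cc(OCc2ccccc2)c2c1C[C@]1(CCC[C@@H](C)O1)OC2=O | intermediate
19 | 2-{[(3S,6'R)-6,8-dihydroxy-6'-methyl-1-oxospiro[isochromane-3,2'-oxan]-5-yl]oxy}-4-methoxybenzoic acid | COc1ccc(C(=O)O)c(Oc2c(O)cc(O)c3c2C[C@]2(CCC[C@@H](C)O2)OC3=O)c1 | intermediate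
20 | hexanoyl chloride | CCCCCC(=O)Cl | starting material
21 | trimethylsulfoxonium iodide | C[S+](C)(C)=O.[I-] | starting material
22 | dimethylsulfoxonium methylide | C=S(C)(C)=O | intermediate (not isolated)
23 | 1-(dimethyloxo-λ6-sulfanylidene)heptan-2-one | CCCCCC(=O)C=S(C)(C)=O | intermediate
24 | 2-{[(3S,6'R)-6,8-dihydroxy-6'-methyl-1-oxospiro[isochromane-3,2'-oxan]-5-yl]oxy}-4-methoxy-6-(2-oxoheptyl)benzoic acid | CCCCCC(=O)Cc1cc(OC)cc(Oc2c(O)cc(O)c3c2C[C@]2(CCC[C@@H](C)O2)OC3=O)c1C(=O)O | intermediate
25 | (3S,6'R)-6,8-dihydroxy-5-[(6-methoxy-1-oxo-3-pentyl-1H-isochromen-8-yl)oxy]-6'-methylspiro[isochromane-3,2'-oxan]-1-one | CCCCCc1cc2cc(OC)cc(Oc3c(O)cc(O)c4c3C[C@]3(CCC[C@@H](C)O3)OC4=O)c2c(=O)o1 | intermediate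
26 | target depsidone CNP0301127.1 | CCCCCC(=O)Cc1cc(OC)cc2c1C(=O)Oc1cc(O)c3c(c1O2)C[C@]1(CCC[C@@H](C)O1)OC3=O | target

**Totals**
Total step count: 14. Longest linear sequence: 11 steps (steps 3 to 10, then 12 to 14).

**Steps most likely to fail**

Step 12. The ylide may be consumed by protonation and O-alkylation of the carboxylic acid or the phenols, or the cationic rhodium may be tied up by the ring B phenols, so that C–H coupling stalls. The fallback sets out from 18 and returns at 25. The carboxylate of 18 would direct an ortho-iodination (Pd(OAc)2, divalent palladium, with PhI(OAc)2 and I2 in DMF) to 2-{[(3S,6'R)-6,8-bis(benzyloxy)-6'-methyl-1-oxospiro[isochromane-3,2'-oxan]-5-yl]oxy}-6-iodo-4-methoxybenzoic acid F1. Coupling of this with hept-1-yne under Pd(PPh3)4 (zerovalent palladium), ZnCl2 and Et3N in DMF at 100 °C, where the carboxylate adds 6-endo to the activated alkyne, would give the dibenzyl isocoumarin F2. Hydrogenolysis over Pd/C, stopped after two equivalents of H2, would free the two phenols and rejoin the route at 25.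

Step 14. The activated carboxyl may be captured by the ketone oxygen faster than by the C6 phenol (enol lactonisation back to 25), or the product may isomerise to 25 during reaction or purification; 25 formed this way can be recycled through step 13. The fallback sets out from 24 and returns at 26. The ketone would be masked with 1,2-bis(trimethylsilyloxy)ethane and catalytic Me3SiOTf (CH2Cl2, −78 to −20 °C, aqueous work-up) to give the dioxolane acid F3. The same carbodiimide closure, now without a competing ketone, would give the depsidone dioxolane F4, and pyridinium p-toluenesulfonate in wet acetone would release the ketone to give 26.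

Step 8. Proton transfer from the lactone or from the first-formed ketone may quench the benzylic anion, so that acylation stalls or gives mixtures. The fallback sets out from 6 and 14 and returns at 17. Lactone 6 would be opened with MeNH(OMe)·HCl and AlMe3 to (R)-5-hydroxy-N-methoxy-N-methylhexanamide F5 and silylated (t-BuMe2SiCl, imidazole) to the silyl ether F6. The anion 15, made from 14 as before, should add once to this Weinreb amide through a stable chelated adduct to give the silyl-protected benzyl ketone F7. Aqueous HCl in THF would then remove the silyl ether and the dioxolane and close the spiro acylketal lactone, returning to 17.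

**Further compounds**
F1 | step 12 | 2-{[(3S,6'R)-6,8-bis(benzyloxy)-6'-methyl-1-oxospiro[isochromane-3,2'-oxan]-5-yl]oxy}-6-iodo-4-methoxybenzoic acid | OC(=O)c1c(I)cc(OC)cc1Oc1c(OCc2ccccc2)cc(OCc2ccccc2)c2c1C[C@]1(CCC[C@@H](C)O1)OC2=O
F2 | step 12 | (3S,6'R)-6,8-bis(benzyloxy)-5-[(6-methoxy-1-oxo-3-pentyl-1H-isochromen-8-yl)oxy]-6'-methylspiro[isochromane-3,2'-oxan]-1-one | CCCCCc1cc2cc(OC)cc(Oc3c(OCc4ccccc4)cc(OCc4ccccc4)c4c3C[C@]3(CCC[C@@H](C)O3)OC4=O)c2c(=O)o1
F3 | step 14 | 2-{[(3S,6'R)-6,8-dihydroxy-6'-methyl-1-oxospiro[isochromane-3,2'-oxan]-5-yl]oxy}-4-methoxy-6-[(2-pentyl-1,3-dioxolan-2-yl)methyl]benzoic acid | CCCCCC1(Cc2cc(OC)cc(Oc3c(O)cc(O)c4c3C[C@]3(CCC[C@@H](C)O3)OC4=O)c2C(=O)O)OCCO1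
F4 | step 14 | ethylene ketal of the target depsidone at the side-chain ketone | CCCCCC1(Cc2cc(OC)cc3c2C(=O)Oc2cc(O)c4c(c2O3)C[C@]2(CCC[C@@H](C)O2)OC4=O)OCCO1
F5 | step 8 | (R)-5-hydroxy-N-methoxy-N-methylhexanamide | C[C@@H](O)CCCC(=O)N(C)OC
F6 | step 8 | (R)-5-[(tert-butyldimethylsilyl)oxy]-N-methoxy-N-methylhexanamide | C[C@@H](O[Si](C)(C)C(C)(C)C)CCCC(=O)N(C)OC
F7 | step 8 | methyl 4,6-bis(benzyloxy)-2-{(6R)-6-[(tert-butyldimethylsilyl)oxy]-2-oxoheptyl}-3-[2-(1,3-dioxolan-2-yl)-5-methoxyphenoxy]benzoate | COC(=O)c1c(CC(=O)CCC[C@@H](C)O[Si](C)(C)C(C)(C)C)c(Oc2cc(OC)ccc2C2OCCO2)c(OCc2ccccc2)cc1OCc1ccccc1
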